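**Retrosynthetic overview**
- Target ⇐ ninefold O-demethylation of a cis,cis-bis(dihydrobenzofuran) nonamethyl ether, with acid-mediated C2 epimerisation of both rings to trans.
- Both dihydrobenzofuran rings (ring A on the stilbene arene, ring B on the middle arene) and all four stereocentres ⇐ one twofold, catalyst-controlled Rh-carbene 1,5 C–H insertion of an achiral bis(diaryldiazomethane), made from a bis-hydrazone.
- Bis-hydrazone ⇐ bis-ketone ⇐ Mitsunobu etherification of a 2-hydroxybenzophenone (stilbene half) with a benzylic alcohol (middle half) that already carries the second benzophenone and a 2,4-dimethoxybenzyl ether.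
- Each hindered benzophenone ⇐ lithiation between two methoxy groups plus 3,5-dimethoxybenzonitrile, then chelation-controlled BCl3 mono-demethylation.
- Ring order: no ring is made before the key step; rings A and B are formed together.

Rh2(PTAD)4, dirhodium tetrakis[N-phthaloyl-(1-adamantyl)glycinate], is used as the enantiomer that gives the 3S sense at both rings; this is assigned by a test on a single-ring model.

**Step 1**
Reactants: 1 (E)-3,4',5-trimethoxystilbene; 2 3,5-dimethoxybenzonitrile
Product: 5 (3,5-dimethoxyphenyl){2,6-dimethoxy-4-[(E)-2-(4-methoxyphenyl)ethenyl]phenyl}methanone, via aryllithium 3 (not isolated), via lithium ketiminate 4 (not isolated)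
Conditions: n-BuLi (1.15 equiv), THF, −20 → 0 °C; then 2, −78 °C → rt; then 2 M HCl, THF, 50 °C
Reagents that add atoms: water, O
Why: Directed ortho-metalation occurs at the position flanked by both methoxy groups, the aryllithium adds once to the nitrile because the ketiminate cannot add again, and acid hydrolysis gives the hindered ketone; no stereocentre is formed.

**Step 2**
Reactants: 5 (3,5-dimethoxyphenyl){2,6-dimethoxy-4-[(E)-2-(4-methoxyphenyl)ethenyl]phenyl}methanone
Product: 6 (3,5-dimethoxyphenyl){2-hydroxy-6-methoxy-4-[(E)-2-(4-methoxyphenyl)ethenyl]phenyl}methanone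
Conditions: BCl3 (1.1 equiv), CH2Cl2, −78 → 0 °C; then H2O
Reagents that add atoms: none
Why: Chelation-controlled BCl3 demethylation cleaves only a methoxy group ortho to the carbonyl, and the boron chelate formed after the first cleavage protects the second (the two ortho groups are equivalent, so either gives 6).

**Step 3**
Reactants: 7 2,4-dimethoxybenzaldehyde; 2 3,5-dimethoxybenzonitrile
Product: 11 3-(3,5-dimethoxybenzoyl)-2,4-dimethoxybenzaldehyde, via lithium amino alkoxide 8 (not isolated), via ring-lithiated amino alkoxide 9 (not isolated), via ketiminate adduct 10 (not isolated)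
Conditions: 1-methylpiperazine, n-BuLi, THF, −20 °C, then 7; then s-BuLi, TMEDA, −78 → −40 °C; then 2, −78 °C → rt; then 2 M HCl, THF, 50 °C
Reagents that add atoms: water, O
Why: Comins in situ protection of the aldehyde as an α-amino alkoxide allows directed ortho-metalation at C3 between the two methoxy groups, nitrile addition stops at the ketiminate, and the acid work-up releases both the aldehyde and the ketone.

**Step 4**
Reactants: 11 3-(3,5-dimethoxybenzoyl)-2,4-dimethoxybenzaldehyde
Product: 12 3-(3,5-dimethoxybenzoyl)-2-hydroxy-4-methoxybenzaldehyde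
Conditions: BCl3 (1.05 equiv), CH2Cl2, −78 → −20 °C; then H2O
Reagents that add atoms: none
Why: Chelation-assisted BCl3 demethylation is expected to select the C2 methoxy group, which is flanked by both carbonyls, ortho to the coplanar aldehyde and twisted out of conjugation, over the C4 methoxy group that has only the twisted ketone next to it.

**Step 5**
Reactants: 12 3-(3,5-dimethoxybenzoyl)-2-hydroxy-4-methoxybenzaldehyde; 13 (2,4-dimethoxyphenyl)methanol
Product: 14 3-(3,5-dimethoxybenzoyl)-2-[(2,4-dimethoxyphenyl)methoxy]-4-methoxybenzaldehyde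
Conditions: PPh3, DIAD, THF, 0 °C → rt
Reagents that add atoms: none
Why: Mitsunobu etherification of an acidic, doubly hydrogen-bonded phenol with a primary benzylic alcohol proceeds under neutral conditions that leave the aldehyde and ketone untouched.

**Step 6**
Reactants: 14 3-(3,5-dimethoxybenzoyl)-2-[(2,4-dimethoxyphenyl)methoxy]-4-methoxybenzaldehyde
Product: 15 (3,5-dimethoxyphenyl){2-[(2,4-dimethoxyphenyl)methoxy]-3-(hydroxymethyl)-6-methoxyphenyl}methanone
Conditions: NaBH4 (0.6 equiv), MeOH/THF, 0 °C, 20 min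
Reagents that add atoms: none
Why: Chemoselective borohydride reduction takes the aldehyde and leaves the diaryl ketone, which is shielded by two ortho alkoxy groups.

**Step 7**
Reactants: 6 (3,5-dimethoxyphenyl){2-hydroxy-6-methoxy-4-[(E)-2-(4-methoxyphenyl)ethenyl]phenyl}methanone; 15 (3,5-dimethoxyphenyl){2-[(2,4-dimethoxyphenyl)methoxy]-3-(hydroxymethyl)-6-methoxyphenyl}methanone
Product: 16 (3,5-dimethoxyphenyl){2-({3-(3,5-dimethoxybenzoyl)-2-[(2,4-dimethoxyphenyl)methoxy]-4-methoxyphenyl}methoxy)-6-methoxy-4-[(E)-2-(4-methoxyphenyl)ethenyl]phenyl}methanone (achiral bis-ketone)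
Conditions: PPh3, DIAD, THF, 0 °C → rt
Reagents that add atoms: none
Why: Mitsunobu etherification joins the 2-hydroxybenzophenone to the activated primary benzylic alcohol by SN2 displacement, so no benzylic halide has to be made.

**Step 8**
Reactants: 16 bis-ketone
Product: 17 bis-hydrazone of 16 (both C=O replaced by C=N–NH2; C=N geometry immaterial)
Conditions: N2H4·H2O (60 equiv), AcOH (1 equiv), n-BuOH, 120 °C, sealed tube, degassed, argon, 48 h
Reagents that add atoms: hydrazine, NN
Why: Acid-catalysed hydrazone condensation is driven by a large excess of the small, strong α-nucleophile at high temperature, which is what the di-ortho-alkoxy ketones need; air is excluded so that no diimide forms to reduce the stilbene.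

**Step 9**
Reactants: 17 bis-hydrazone
Product: 19 (2R,3S)-3-(3,5-dimethoxyphenyl)-2-[(2R,3S)-2-(2,4-dimethoxyphenyl)-3-(3,5-dimethoxyphenyl)-4-methoxy-2,3-dihydro-1-benzofuran-7-yl]-4-methoxy-6-[(E)-2-(4-methoxyphenyl)ethenyl]-2,3-dihydro-1-benzofuran (cis,cis), via bis(diazo) compound 18 (not isolated)
Conditions: MnO2 (20 equiv), CH2Cl2, 0 °C, 1 h; filter under argon; filtrate added over 3 h to Rh2(PTAD)4 (2 mol %; enantiomer chosen for 3S), CH2Cl2, −20 °C → rt
Reagents that add atoms: none
Why: Proposed new method: twofold use in one flask of the known enantioselective intramolecular 1,5 C–H insertion of donor/donor rhodium carbenes generated from hydrazones by MnO2 oxidation (closest known reaction: the single-ring synthesis of cis-2,3-diaryl-2,3-dihydrobenzofurans from 2-benzyloxybenzophenone hydrazones); each diaryl carbene sits ortho to an electron-rich aryl-CH2-O group whose hydridic C–H is far more reactive than the other ortho OCH3, the two sites are too far apart to interfere, the chiral carboxylate pocket fixes the carbene face so that both C3 centres become S, suprafacial insertion gives the cis (2R) arrangement in each ring, two independent catalyst-controlled events raise the ee of the major diastereomer (Horeau amplification), and slow addition suppresses azine formation.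

**Step 10**
Reactants: 19 cis,cis-bis(dihydrobenzofuran) nonamethyl ether
Product: 20 Gnetumontanin B, (2S,3S)-2-[(2S,3S)-2-(2,4-dihydroxyphenyl)-3-(3,5-dihydroxyphenyl)-4-hydroxy-2,3-dihydro-1-benzofuran-7-yl]-3-(3,5-dihydroxyphenyl)-6-[(E)-2-(4-hydroxyphenyl)ethenyl]-2,3-dihydro-1-benzofuran-4-ol
Conditions: BBr3 (30 equiv), CH2Cl2, −78 °C → rt, 8 h; MeOH at −78 °C, then H2O
Reagents that add atoms: none
Why: BBr3 ether cleavage removes all nine methyl groups, while reversible Lewis-acid ionisation of each benzylic C2–O bond (cation stabilised by the ortho/para oxygens of the C2 aryl group) and 5-exo reclosure epimerises C2 only, so each cis ring relaxes to the more stable trans ring with C3 untouched, (2R,3S) → (2S,3S) in both rings.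

**Compound list**
1 | (E)-3,4',5-trimethoxystilbene (resveratrol trimethyl ether) | COc1ccc(/C=C/c2cc(OC)cc(OC)c2)cc1 | starting material
2 | 3,5-dimethoxybenzonitrile | COc1cc(OC)cc(C#N)c1 | starting material
3 | {2,6-dimethoxy-4-[(E)-2-(4-methoxyphenyl)ethenyl]phenyl}lithium (not isolated) | COc1ccc(/C=C/c2cc(OC)c([Li])c(OC)c2)cc1 | intermediate
4 | N-lithio ketimine of 5 (not isolated) | COc1ccc(/C=C/c2cc(OC)c(C(=N[Li])c3cc(OC)cc(OC)c3)c(OC)c2)cc1 | intermediate
5 | (3,5-dimethoxyphenyl){2,6-dimethoxy-4-[(E)-2-(4-methoxyphenyl)ethenyl]phenyl}methanone | COc1ccc(/C=C/c2cc(OC)c(C(=O)c3cc(OC)cc(OC)c3)c(OC)c2)cc1 | intermediate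
6 | (3,5-dimethoxyphenyl){2-hydroxy-6-methoxy-4-[(E)-2-(4-methoxyphenyl)ethenyl]phenyl}methanone | COc1ccc(/C=C/c2cc(O)c(C(=O)c3cc(OC)cc(OC)c3)c(OC)c2)cc1 | intermediate
7 | 2,4-dimethoxybenzaldehyde | COc1ccc(C=O)c(OC)c1 | starting material
8 | lithium (2,4-dimethoxyphenyl)(4-methylpiperazin-1-yl)methanolate (not isolated) | COc1ccc(C(O[Li])N2CCN(C)CC2)c(OC)c1 | intermediate
9 | 3-lithio derivative of 8 (not isolated) | COc1ccc(C(O[Li])N2CCN(C)CC2)c(OC)c1[Li] | intermediate
10 | N-lithio ketimine formed from 9 and nitrile 2, amino alkoxide still in place (not isolated) | COc1ccc(C(O[Li])N2CCN(C)CC2)c(OC)c1C(=N[Li])c1cc(OC)cc(OC)c1 | intermediate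
11 | 3-(3,5-dimethoxybenzoyl)-2,4-dimethoxybenzaldehyde | COc1ccc(C=O)c(OC)c1C(=O)c1cc(OC)cc(OC)c1 | intermediate
12 | 3-(3,5-dimethoxybenzoyl)-2-hydroxy-4-methoxybenzaldehyde | COc1ccc(C=O)c(O)c1C(=O)c1cc(OC)cc(OC)c1 | intermediate
13 | (2,4-dimethoxyphenyl)methanol | COc1ccc(CO)c(OC)c1 | starting material
14 | 3-(3,5-dimethoxybenzoyl)-2-[(2,4-dimethoxyphenyl)methoxy]-4-methoxybenzaldehyde | COc1ccc(C=O)c(OCc2ccc(OC)cc2OC)c1C(=O)c1cc(OC)cc(OC)c1 | intermediate
15 | (3,5-dimethoxyphenyl){2-[(2,4-dimethoxyphenyl)methoxy]-3-(hydroxymethyl)-6-methoxyphenyl}methanone | COc1ccc(CO)c(OCc2ccc(OC)cc2OC)c1C(=O)c1cc(OC)cc(OC)c1 | intermediate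
16 | bis-ketone (achiral; E alkene) | COc1ccc(/C=C/c2cc(OC)c(C(=O)c3cc(OC)cc(OC)c3)c(OCc3ccc(OC)c(C(=O)c4cc(OC)cc(OC)c4)c3OCc3ccc(OC)cc3OC)c2)cc1 | intermediate
17 | bis-hydrazone of 16 | COc1ccc(/C=C/c2cc(OC)c(C(=NN)c3cc(OC)cc(OC)c3)c(OCc3ccc(OC)c(C(=NN)c4cc(OC)cc(OC)c4)c3OCc3ccc(OC)cc3OC)c2)cc1 | intermediate
18 | bis(diaryldiazomethane) from 17 (not isolated) | COc1ccc(/C=C/c2cc(OC)c(C(=[N+]=[N-])c3cc(OC)cc(OC)c3)c(OCc3ccc(OC)c(C(=[N+]=[N-])c4cc(OC)cc(OC)c4)c3OCc3ccc(OC)cc3OC)c2)cc1 | intermediate
19 | cis,cis-bis(dihydrobenzofuran) nonamethyl ether, (2R,3S) in ring A and (2R,3S) in ring B | COc1ccc(/C=C/c2cc(OC)c3c(c2)O[C@@H](c2ccc(OC)c4c2O[C@@H](c2ccc(OC)cc2OC)[C@H]4c2cc(OC)cc(OC)c2)[C@H]3c2cc(OC)cc(OC)c2)cc1 | intermediate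
20 | Gnetumontanin B, (2S,3S) in ring A and (2S,3S) in ring B, both trans | Oc1ccc(/C=C/c2cc(O)c3c(c2)O[C@H](c2ccc(O)c4c2O[C@H](c2ccc(O)cc2O)[C@H]4c2cc(O)cc(O)c2)[C@H]3c2cc(O)cc(O)c2)cc1 | target

**Totals**
Total step count: 10. Longest linear sequence: 8 (steps 3 to 10, from 7); the stilbene branch (steps 1 and 2) joins at step 7.

**Three steps most likely to fail**

Step 9, twofold C–H insertion. Possible failures are azine or oligomer formation from two diazo groups in one molecule, or poor control in one of the two events. The fallback forms the rings one at a time and sets out from 15. Silylation (TBSCl, imidazole, DMF) gives {2-[(2,4-dimethoxyphenyl)methoxy]-3-({[tert-butyl(dimethyl)silyl]oxy}methyl)-6-methoxyphenyl}(3,5-dimethoxyphenyl)methanone F1. Hydrazine as in step 8 gives its hydrazone F2, and MnO2 gives the diazo compound F3 in the flask. Rh2(PTAD)4 of the required handedness closes ring B alone to the cis silyl ether tert-butyl{[(2R,3S)-2-(2,4-dimethoxyphenyl)-3-(3,5-dimethoxyphenyl)-4-methoxy-2,3-dihydro-1-benzofuran-7-yl]methoxy}dimethylsilane F4. TBAF in THF frees the alcohol [(2R,3S)-2-(2,4-dimethoxyphenyl)-3-(3,5-dimethoxyphenyl)-4-methoxy-2,3-dihydro-1-benzofuran-7-yl]methanol F5. Mitsunobu coupling with 6 gives the ring-B-containing aryl ether ketone F6, which is converted to its hydrazone F7 and then to the diazo compound F8. A second, single insertion closes ring A, and the sequence comes back to the route at 19. Each insertion is then a single-ring case.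

Step 8, bis-hydrazone formation on two di-ortho-alkoxy benzophenones. The ketones may not condense fully even under forcing conditions. The fallback sets out from 16: thionation with Lawesson's reagent (toluene, 110 °C) gives the bis(thioketone) F9, whose far more electrophilic C=S groups exchange with N2H4·H2O in THF/EtOH at room temperature, coming back to the route at 17.

Step 10, ninefold demethylation with concurrent epimerisation. The Lewis acid may open the electron-rich dihydrobenzofurans irreversibly or attack the free phenolic stilbene. The fallback separates the two events and sets out from 19: catalytic TFA in CH2Cl2 (0 °C → rt) epimerises both C2 centres on the fully protected compound to give the trans,trans nonamethyl ether with (2S,3S) configuration in both rings F10, checked by the H2/H3 coupling constants. Basic SN2 demethylation with sodium ethanethiolate in DMF at 150 °C under argon then comes back to the route at 20.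

**Further compounds**
F1 | step 9 | {2-[(2,4-dimethoxyphenyl)methoxy]-3-({[tert-butyl(dimethyl)silyl]oxy}methyl)-6-methoxyphenyl}(3,5-dimethoxyphenyl)methanone | COc1ccc(CO[Si](C)(C)C(C)(C)C)c(OCc2ccc(OC)cc2OC)c1C(=O)c1cc(OC)cc(OC)c1
F2 | step 9 | hydrazone of F1 | COc1ccc(CO[Si](C)(C)C(C)(C)C)c(OCc2ccc(OC)cc2OC)c1C(=NN)c1cc(OC)cc(OC)c1
F3 | step 9 | diazo compound from F2 | COc1ccc(CO[Si](C)(C)C(C)(C)C)c(OCc2ccc(OC)cc2OC)c1C(=[N+]=[N-])c1cc(OC)cc(OC)c1
F4 | step 9 | tert-butyl{[(2R,3S)-2-(2,4-dimethoxyphenyl)-3-(3,5-dimethoxyphenyl)-4-methoxy-2,3-dihydro-1-benzofuran-7-yl]methoxy}dimethylsilane (cis) | CC(C)(C)[Si](C)(C)OCc1ccc(OC)c2c1O[C@@H](c1ccc(OC)cc1OC)[C@H]2c1cc(OC)cc(OC)c1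
F5 | step 9 | [(2R,3S)-2-(2,4-dimethoxyphenyl)-3-(3,5-dimethoxyphenyl)-4-methoxy-2,3-dihydro-1-benzofuran-7-yl]methanol (cis) | OCc1ccc(OC)c2c1O[C@@H](c1ccc(OC)cc1OC)[C@H]2c1cc(OC)cc(OC)c1
F6 | step 9 | (3,5-dimethoxyphenyl){2-{[(2R,3S)-2-(2,4-dimethoxyphenyl)-3-(3,5-dimethoxyphenyl)-4-methoxy-2,3-dihydro-1-benzofuran-7-yl]methoxy}-6-methoxy-4-[(E)-2-(4-methoxyphenyl)ethenyl]phenyl}methanone | COc1ccc(/C=C/c2cc(OC)c(C(=O)c3cc(OC)cc(OC)c3)c(OCc3ccc(OC)c4c3O[C@@H](c3ccc(OC)cc3OC)[C@H]4c3cc(OC)cc(OC)c3)c2)cc1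
F7 | step 9 | hydrazone of F6 | COc1ccc(/C=C/c2cc(OC)c(C(=NN)c3cc(OC)cc(OC)c3)c(OCc3ccc(OC)c4c3O[C@@H](c3ccc(OC)cc3OC)[C@H]4c3cc(OC)cc(OC)c3)c2)cc1
F8 | step 9 | diazo compound from F7 | COc1ccc(/C=C/c2cc(OC)c(C(=[N+]=[N-])c3cc(OC)cc(OC)c3)c(OCc3ccc(OC)c4c3O[C@@H](c3ccc(OC)cc3OC)[C@H]4c3cc(OC)cc(OC)c3)c2)cc1
F9 | step 8 | bis(thioketone) of 16 (both C=O replaced by C=S) | COc1ccc(/C=C/c2cc(OC)c(C(=S)c3cc(OC)cc(OC)c3)c(OCc3ccc(OC)c(C(=S)c4cc(OC)cc(OC)c4)c3OCc3ccc(OC)cc3OC)c2)cc1
F10 | step 10 | trans,trans-bis(dihydrobenzofuran) nonamethyl ether, (2S,3S) in ring A and (2S,3S) in ring B | COc1ccc(/C=C/c2cc(OC)c3c(c2)O[C@H](c2ccc(OC)c4c2O[C@H](c2ccc(OC)cc2OC)[C@H]4c2cc(OC)cc(OC)c2)[C@H]3c2cc(OC)cc(OC)c2)cc1
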